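**Strategy.** The target is cut at the spiro-dihydropyran (ring D) into 5-epi-isoalantolactone and an ent-elemane enal, united last by a hetero-Diels–Alder reaction. Everything rests on the cyclohexane of the elemane half (ring E). Its quaternary carbon (methyl, vinyl) and the adjacent methine that carries the isopropenyl group come from an E-configured ene-dicarbonyl, and the other four ring carbons from a 2-silyloxy diene. One catalytic asymmetric Diels–Alder reaction closes ring E by joining that methine to its CH2 neighbour (and the quaternary carbon to the opposite CH2). It fixes both stereocentres and leaves a ketone where the side chain is grown. The precursors are acyclic: (2E)-2-methyl-4-oxopent-2-enal and 2-(triisopropylsilyloxy)butadiene.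

Key step: step 3

Remark on the target: its eudesmanolide half has a cis-fused decalin (5β-H, 10β-CH3, 7α-H, 8α-H), so it is the C-5 epimer of isoalantolactone; its elemane half is the enantiomer of the β-elemene series.

Assumption on the catalyst: the (R)-oxazaborolidinium ion is taken to expose the (2Si,3Si) face of the formyl-bound enal 5, by the accepted binding model for α-branched acroleins. If the opposite sense is found, the enantiomeric catalyst is used with no other change.

Assumption on starting material: (+)-isoalantolactone is bought and serves as chiral-pool material for the lactone half.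

**Step 1**
Reactants: 1 but-3-en-2-one (methyl vinyl ketone)
Product: 2 2-[(triisopropylsilyl)oxy]buta-1,3-diene
Conditions: i-Pr3SiOTf, Et3N, Et2O, 0 °C → rt
Reagents that add atoms: triisopropylsilyl trifluoromethanesulfonate, CC(C)[Si](OS(=O)(=O)C(F)(F)F)(C(C)C)C(C)C
Why: Soft enolisation and O-silylation of the methyl ketone (silyl enol ether formation) gives the cross-conjugated 2-silyloxy diene, the bulky silyl group being chosen for stability toward the acidic catalyst of step 3.

**Step 2**
Reactants: 3 2-oxopropanal (methylglyoxal, 40 % in water); 4 2-(triphenylphosphoranylidene)propanal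
Product: 5 (2E)-2-methyl-4-oxopent-2-enal
Conditions: CH2Cl2/H2O, rt
Reagents that add atoms: none
Why: Wittig olefination with a stabilised formyl ylide reacts only at the aldehyde carbon of the 1,2-dicarbonyl compound and should give the E alkene (acetyl trans to formyl), the geometry that later places methyl and isopropenyl cis on ring E.

**Step 3**
Reactants: 5 (2E)-2-methyl-4-oxopent-2-enal; 2 2-[(triisopropylsilyl)oxy]buta-1,3-diene
Product: 6 (1S,6S)-6-acetyl-1-methyl-4-[(triisopropylsilyl)oxy]cyclohex-3-ene-1-carbaldehyde
Conditions: (R)-3,3-diphenyl-1-(2-methylphenyl)tetrahydro-1H,3H-pyrrolo[1,2-c][1,3,2]oxazaborole (20 mol %), HNTf2 (18 mol %), CH2Cl2, −78 → −40 °C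
Reagents that add atoms: none
Why: The oxazaborolidinium ion binds the formyl oxygen of 5 and lowers the LUMO of the s-trans enal, and diene 2 adds in a concerted, asynchronous [4+2] cycloaddition whose leading bond runs from the nucleophilic CH2 terminus of the silyl dienol ether to the acetyl-bearing β-carbon. The closest known reaction type is the catalytic enantioselective Diels–Alder reaction of 2-silyloxybuta-1,3-dienes with α-branched acroleins. Ring E is closed by an intermolecular [4+2] union of a four-carbon and a two-carbon component, in which the bonds C-5–C-6 (ring CH2 to the acetyl-bearing methine) and C-1–C-2 (quaternary carbon to the other CH2) of 6 form in the same step. The relative configuration of the two new stereocentres follows from the E geometry of the dienophile (suprafacial addition keeps formyl and acetyl trans, hence methyl and acetyl cis), and their absolute configuration is set by the catalyst, which shields one face of the bound enal so that the diene adds to the (2Si,3Si) face. The step needs the "para" regiochemistry (silyloxy carbon opposite the formyl-bearing carbon), secured by pairing the nucleophilic diene terminus with the β-carbon of the catalyst-bound enal, and catalyst binding at the aldehyde and not the ketone, secured by the lower hindrance of the formyl group; endo/exo selectivity is irrelevant because the diene termini are unsubstituted.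

**Step 4**
Reactants: 6 (1S,6S)-6-acetyl-1-methyl-4-[(triisopropylsilyl)oxy]cyclohex-3-ene-1-carbaldehyde
Product: 8 (3R,4R)-4-ethenyl-4-methyl-3-(prop-1-en-2-yl)cyclohexan-1-one, via silyl enol ether triene 7 (not isolated)
Conditions: Cp2TiMe2 (5 equiv), toluene/THF, 65 °C; then aq. HCl (2 M), THF, rt
Reagents that add atoms: bis(cyclopentadienyl)dimethyltitanium, C[Ti](C)(C1C=CC=C1)C1C=CC=C1
Why: Petasis methylenation is non-basic, so formyl and acetyl become vinyl and isopropenyl without enolisation of the stereocentre next to the acetyl group or aldol closure of the 1,4-dicarbonyl unit, and mild acid then hydrolyses the silyl enol ether to the ketone.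

**Step 5**
Reactants: 8 (3R,4R)-4-ethenyl-4-methyl-3-(prop-1-en-2-yl)cyclohexan-1-one
Product: 9 (3R,4R)-4-ethenyl-4-methyl-3-(prop-1-en-2-yl)cyclohexane-1-carbonitrile (both C-1 epimers)
Conditions: TosMIC, KOt-Bu, EtOH (1.5 equiv), DME, 0 → 35 °C
Reagents that add atoms: p-toluenesulfonylmethyl isocyanide, [C-]#[N+]CS(=O)(=O)c1ccc(C)cc1
Why: Van Leusen reductive cyanation converts the ketone into the homologous nitrile with one added carbon; the new stereocentre is not controlled here because it is equilibrated in step 6.

**Step 6**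
Reactants: 9 (3R,4R)-4-ethenyl-4-methyl-3-(prop-1-en-2-yl)cyclohexane-1-carbonitrile (both C-1 epimers)
Product: 12 1-[(1S,3R,4R)-4-ethenyl-4-methyl-3-(prop-1-en-2-yl)cyclohexyl]ethan-1-one, via lithium ketimide 10 (not isolated), via epimeric ketone mixture 11 (not isolated)
Conditions: MeLi, Et2O, 0 °C; aq. HCl (1 M), rt; then NaOMe (cat.), MeOH, rt
Reagents that add atoms: methyllithium, [Li]C; water, O
Why: Addition of the organolithium to the nitrile and hydrolysis of the ketimide give the methyl ketone, and base-mediated enolisation (thermodynamic epimerisation) places the acetyl group equatorial, cis to the equatorial isopropenyl group, which sets C-1 as S.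

**Step 7**
Reactants: 12 1-[(1S,3R,4R)-4-ethenyl-4-methyl-3-(prop-1-en-2-yl)cyclohexyl]ethan-1-one
Product: 13 1-[(1S,3R,4R)-4-ethenyl-4-methyl-3-(prop-1-en-2-yl)cyclohexyl]ethenyl trifluoromethanesulfonate
Conditions: KN(SiMe3)2, THF, −78 °C; then PhNTf2, −78 → 0 °C
Reagents that add atoms: N-phenylbis(trifluoromethanesulfonimide), O=S(=O)(N(c1ccccc1)S(=O)(=O)C(F)(F)F)C(F)(F)F
Why: Kinetic deprotonation at the unhindered methyl group and O-sulfonylation of the enolate (enol triflate formation) give the 1,1-disubstituted vinyl triflate without touching the methine stereocentre.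

**Step 8**
Reactants: 13 1-[(1S,3R,4R)-4-ethenyl-4-methyl-3-(prop-1-en-2-yl)cyclohexyl]ethenyl trifluoromethanesulfonate
Product: 14 2-[(1S,3R,4R)-4-ethenyl-4-methyl-3-(prop-1-en-2-yl)cyclohexyl]prop-2-enal
Conditions: Pd(PPh3)4 (5 mol %), CO (1 atm), Bu3SnH (slow addition), LiCl, THF, 50 °C
Reagents that add atoms: carbon monoxide, [C-]#[O+]
Why: Palladium-catalysed reductive carbonylation (formylation) of the vinyl triflate, by oxidative addition to zerovalent palladium, CO insertion and hydride transfer from the tin hydride, gives the 2-substituted acrolein while the unactivated alkenes stay out of the reaction.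

**Step 9**
Reactants: 15 (+)-isoalantolactone (5αH-eudesma-4(15),11(13)-dien-12,8β-olide)
Product: 17 4-oxo-15-nor-5αH-eudesm-11(13)-en-12,8β-olide, via ozonide 16 (not isolated)
Conditions: O3, CH2Cl2, −78 °C (Sudan Red 7B end point); then Me2S, −78 °C → rt
Reagents that add atoms: ozone, [O-][O+]=O
Why: Ozonolysis is chemoselective for the electron-rich 4(15)-methylene over the electron-poor methylene lactone when ozone addition is stopped at the indicator end point, and reductive work-up gives the 4-ketone with all stereocentres untouched.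

**Step 10**
Reactants: 17 4-oxo-15-nor-5αH-eudesm-11(13)-en-12,8β-olide
Product: 18 4-oxo-15-nor-5βH-eudesm-11(13)-en-12,8β-olide
Conditions: p-TsOH·H2O (10 mol %), toluene, 60 °C; chromatography, recovered 17 resubmitted
Reagents that add atoms: none
Why: Acid-catalysed enolisation toward C-5 equilibrates the ring fusion (thermodynamic epimerisation); the cis-fused ketone escapes the 1,3-diaxial contact between the angular methyl group and the lactone oxygen of the trans series and should be a main component of the mixture, from which it is separated.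

**Step 11**
Reactants: 18 4-oxo-15-nor-5βH-eudesm-11(13)-en-12,8β-olide
Product: 19 5βH-eudesma-4(15),11(13)-dien-12,8β-olide (5-epi-isoalantolactone)
Conditions: Zn, CH2Br2, TiCl4, THF/CH2Cl2, 0 °C → rt
Reagents that add atoms: dibromomethane, BrCBr
Why: Lombardo methylenation is chemoselective for the ketone over the lactone carbonyl and, being non-basic, does not enolise the ketone, so the cis ring fusion from step 10 is kept.

**Step 12**
Reactants: 14 2-[(1S,3R,4R)-4-ethenyl-4-methyl-3-(prop-1-en-2-yl)cyclohexyl]prop-2-enal; 19 5βH-eudesma-4(15),11(13)-dien-12,8β-olide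
Product: 20 target spiro dimer
Conditions: 19 (3 equiv), BHT (cat.), toluene, 110 °C, sealed tube
Reagents that add atoms: none
Why: Thermal inverse-electron-demand hetero-Diels–Alder reaction in which enal 14 acts as the 1-oxadiene and the exocyclic methylene of lactone 19 as the dienophile, with the regiochemistry of acrolein dimerisation (oxygen to the lactone α-carbon); the oxadiene should add to the convex face of the cis-fused lactone, syn to H-7 and H-8, which sets the spiro carbon as R, and the excess of 19 suppresses self-reaction of 14.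

**Compound list**

1 | but-3-en-2-one (methyl vinyl ketone) | CC(=O)C=C | starting material
2 | 2-[(triisopropylsilyl)oxy]buta-1,3-diene | C=CC(=C)O[Si](C(C)C)(C(C)C)C(C)C | intermediate
3 | 2-oxopropanal (methylglyoxal) | CC(=O)C=O | starting material
4 | 2-(triphenylphosphoranylidene)propanal | CC(C=O)=P(c1ccccc1)(c1ccccc1)c1ccccc1 | starting material
5 | (2E)-2-methyl-4-oxopent-2-enal | CC(=O)/C=C(\C)C=O | intermediate
6 | (1S,6S)-6-acetyl-1-methyl-4-[(triisopropylsilyl)oxy]cyclohex-3-ene-1-carbaldehyde | O=C[C@@]1(C)CC=C(O[Si](C(C)C)(C(C)C)C(C)C)C[C@@H]1C(C)=O | intermediate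
7 | triisopropyl{[(4R,5R)-4-ethenyl-4-methyl-5-(prop-1-en-2-yl)cyclohex-1-en-1-yl]oxy}silane | C=C[C@@]1(C)CC=C(O[Si](C(C)C)(C(C)C)C(C)C)C[C@@H]1C(=C)C | intermediate
8 | (3R,4R)-4-ethenyl-4-methyl-3-(prop-1-en-2-yl)cyclohexan-1-one | C=C[C@@]1(C)CCC(=O)C[C@@H]1C(=C)C | intermediate
9 | (3R,4R)-4-ethenyl-4-methyl-3-(prop-1-en-2-yl)cyclohexane-1-carbonitrile, both C-1 epimers | C=C[C@@]1(C)CCC(C#N)C[C@@H]1C(=C)C | intermediate
10 | lithium 1-[(3R,4R)-4-ethenyl-4-methyl-3-(prop-1-en-2-yl)cyclohexyl]ethan-1-iminide, both C-1 epimers | C=C[C@@]1(C)CCC(C(C)=N[Li])C[C@@H]1C(=C)C | intermediate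
11 | 1-[(3R,4R)-4-ethenyl-4-methyl-3-(prop-1-en-2-yl)cyclohexyl]ethan-1-one, both C-1 epimers | C=C[C@@]1(C)CCC(C(C)=O)C[C@@H]1C(=C)C | intermediate
12 | 1-[(1S,3R,4R)-4-ethenyl-4-methyl-3-(prop-1-en-2-yl)cyclohexyl]ethan-1-one | C=C[C@@]1(C)CC[C@H](C(C)=O)C[C@@H]1C(=C)C | intermediate
13 | 1-[(1S,3R,4R)-4-ethenyl-4-methyl-3-(prop-1-en-2-yl)cyclohexyl]ethenyl trifluoromethanesulfonate | C=C[C@@]1(C)CC[C@H](C(=C)OS(=O)(=O)C(F)(F)F)C[C@@H]1C(=C)C | intermediate
14 | 2-[(1S,3R,4R)-4-ethenyl-4-methyl-3-(prop-1-en-2-yl)cyclohexyl]prop-2-enal (ent-elema-1,3,11(13)-trien-12-al) | C=C[C@@]1(C)CC[C@H](C(=C)C=O)C[C@@H]1C(=C)C | intermediate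
15 | (+)-isoalantolactone, 5αH-eudesma-4(15),11(13)-dien-12,8β-olide, (3aR,4aS,8aR,9aR) | C[C@]12CCCC(=C)[C@@H]1C[C@H]3[C@@H](C2)OC(=O)C3=C | starting material
16 | ozonide of 15 (spiro-1,2,4-trioxolane at C-4, lactone unchanged) | C[C@]12CCCC3(OCOO3)[C@@H]1C[C@H]3[C@@H](C2)OC(=O)C3=C | intermediate
17 | 4-oxo-15-nor-5αH-eudesm-11(13)-en-12,8β-olide (trans-fused decalone) | C[C@]12CCCC(=O)[C@@H]1C[C@H]3[C@@H](C2)OC(=O)C3=C | intermediate
18 | 4-oxo-15-nor-5βH-eudesm-11(13)-en-12,8β-olide (cis-fused decalone) | C[C@]12CCCC(=O)[C@H]1C[C@H]3[C@@H](C2)OC(=O)C3=C | intermediate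
19 | 5βH-eudesma-4(15),11(13)-dien-12,8β-olide (5-epi-isoalantolactone), (3aR,4aR,8aR,9aR) | C[C@]12CCCC(=C)[C@H]1C[C@H]3[C@@H](C2)OC(=O)C3=C | intermediate
20 | target: 5βH-eudesm-4(15)-en-12,8β-olide whose C-11 (R) is the spiro C-2 of a 3,4-dihydro-2H-pyran that carries at C-5 the (1S,3R,4R)-4-ethenyl-4-methyl-3-(prop-1-en-2-yl)cyclohexyl group | C=C[C@@]1(C)CC[C@H](C2=CO[C@@]3(CC2)C(=O)O[C@@H]2C[C@@]4(C)CCCC(=C)[C@H]4C[C@@H]23)C[C@@H]1C(=C)C | target

**Step count.** Total: 12 steps. Longest linear sequence: 8 steps (2, 3, 4, 5, 6, 7, 8, 12).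

**Steps most likely to fail**

Step 3. The ketone carbonyl of 5 may compete with the formyl group for the chiral Lewis acid, which would erode regio- and facial selectivity, and the silyl dienol ether may add to the formyl group in a Mukaiyama aldol sense. The fallback sets out from 2 and uses a dienophile with only one strongly basic carbonyl, commercially available ethyl (2E)-3-methyl-4-oxobut-2-enoate. The same catalysed cycloaddition should give ethyl (1S,6S)-6-formyl-6-methyl-3-[(triisopropylsilyl)oxy]cyclohex-3-ene-1-carboxylate F1. Wittig methylenation with Ph3P=CH2 gives ethyl (1S,6R)-6-ethenyl-6-methyl-3-[(triisopropylsilyl)oxy]cyclohex-3-ene-1-carboxylate F2. Excess MeLi with CeCl3 gives 2-{(1S,6R)-6-ethenyl-6-methyl-3-[(triisopropylsilyl)oxy]cyclohex-3-en-1-yl}propan-2-ol F3. Syn elimination with Burgess reagent toward a methyl group gives the isopropenyl compound 7, where the route is rejoined; 7 is hydrolysed to 8 as in the second stage of step 4.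

Step 10. The epimerisation equilibrium at the ring fusion may lie unfavourably or be reached only slowly, leaving much trans ketone to recycle. The fallback replaces thermodynamic by kinetic control and sets out from 17. Equilibrating silylation (Me3SiCl, NaI, Et3N, MeCN) gives the tetrasubstituted enol ether 4-[(trimethylsilyl)oxy]-15-nor-eudesma-4,11(13)-dien-12,8β-olide F4. Protonation at C-5 with HCl in THF at −78 °C is then tried, since kinetic protonation of ring-fusion enol derivatives of 1-decalones is known to favour the cis-fused ketone (equatorial approach with respect to ring B, away from the two axial hydrogens of the α face). The route is rejoined at 18.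

Step 12. Self-cycloaddition and polymerisation of enal 14 may outpace the cross reaction at the temperature needed, and addition to the two faces of the methylene lactone may not be fully selective. The fallback builds ring D stepwise and sets out from 19 and 14. Nucleophilic epoxidation of the methylene lactone of 19 (t-BuOOH, DBU, CH2Cl2) from the convex face gives the spiro-epoxy lactone 11,13-epoxy-5βH-eudesm-4(15)-en-12,8β-olide F5. Opening at the CH2 terminus with MgI2 gives the iodohydrin 11-hydroxy-13-iodo-5βH-eudesm-4(15)-en-12,8β-olide F6. Giese addition of the derived primary radical to the CH2 terminus of enal 14 (Bu3SnH, Et3B, air, toluene, 0 °C) gives the δ-hydroxy aldehyde, 2-(elemane cyclohexyl)-4-(11-hydroxy-lactone-11-yl)butanal F7. Acid-catalysed lactol formation and dehydration (pyridinium p-toluenesulfonate, toluene, molecular sieves, 60 °C) close the dihydropyran and rejoin the route at 20.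

**Further compounds**

F1 | step 3 | ethyl (1S,6S)-6-formyl-6-methyl-3-[(triisopropylsilyl)oxy]cyclohex-3-ene-1-carboxylate | O=C[C@@]1(C)CC=C(O[Si](C(C)C)(C(C)C)C(C)C)C[C@@H]1C(=O)OCC
F2 | step 3 | ethyl (1S,6R)-6-ethenyl-6-methyl-3-[(triisopropylsilyl)oxy]cyclohex-3-ene-1-carboxylate | C=C[C@@]1(C)CC=C(O[Si](C(C)C)(C(C)C)C(C)C)C[C@@H]1C(=O)OCC
F3 | step 3 | 2-{(1S,6R)-6-ethenyl-6-methyl-3-[(triisopropylsilyl)oxy]cyclohex-3-en-1-yl}propan-2-ol | C=C[C@@]1(C)CC=C(O[Si](C(C)C)(C(C)C)C(C)C)C[C@@H]1C(C)(C)O
F4 | step 10 | 4-[(trimethylsilyl)oxy]-15-nor-eudesma-4,11(13)-dien-12,8β-olide | C[C@]12CCCC(O[Si](C)(C)C)=C1C[C@H]3[C@@H](C2)OC(=O)C3=C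
F5 | step 12 | 11,13-epoxy-5βH-eudesm-4(15)-en-12,8β-olide (epoxide oxygen syn to H-7) | C[C@]12CCCC(=C)[C@H]1C[C@H]3[C@@H](C2)OC(=O)[C@@]34CO4
F6 | step 12 | 11-hydroxy-13-iodo-5βH-eudesm-4(15)-en-12,8β-olide (hydroxyl syn to H-7) | C[C@]12CCCC(=C)[C@H]1C[C@H]3[C@@H](C2)OC(=O)[C@@]3(O)CI
F7 | step 12 | 2-[(1S,3R,4R)-4-ethenyl-4-methyl-3-(prop-1-en-2-yl)cyclohexyl]-4-(11-hydroxy-12-oxo-5βH-eudesm-4(15)-en-12,8β-olid-11-yl)butanal, both epimers at the formyl-bearing carbon | C=C[C@@]1(C)CC[C@H](C(C=O)CC[C@]3(O)C(=O)O[C@@H]2C[C@@]4(C)CCCC(=C)[C@H]4C[C@@H]23)C[C@@H]1C(=C)C
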